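**Plan**

- Feature: the 2-pyrone ring (O1, C2–C6) is the enol lactone of a (Z)-2-en-4-ynoic acid. Cutting O1–C6 and C4–C5 gives a tert-butyl (Z)-β-triflyloxy enoate (C2, C3 with the ethyl tether, C4 with its methyl) and 3-ethynylfuran (C5, C6 and the furan ring).
- The enoate goes back to a β-keto ester, cut at the tether CH2–C3 bond into tert-butyl acetoacetate and a core acetaldehyde whose CHO carbon was the inner alkene carbon of an allyl group on C3a.
- In the core, the lactone C(=O)–O bond and the C3a–allyl bond are cut: a 1,2-allyl shift (semipinacol) on an epoxy carbinol made from a purchased cyclohexenone ester builds C3a.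
- Forward: the carbocycle is bought, the trans-fused γ-lactone closes next, the enone is introduced, the chain is joined by reductive Knoevenagel alkylation, and the pyrone ring closes last.
- Stereochemistry: a CBS reduction sets one carbinol, hydroxyl-directed epoxidation relays it to C7a, and the stereospecific allyl shift (inversion at the migration terminus) sets C3a with the side chain anti to the C7a hydroxyl; the relay carbon ends as the C4 ketone.

Key step: step 15

Remark: the descriptors (3aR,7aR) correspond to a trans-fused lactone, with the C7a hydroxyl anti to the C3a side chain and gauche to the lactone CH2O; the route is built for this relationship (TBS = tert-butyldimethylsilyl).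

Step 1
Reactants: 1 (tributylstannyl)methanol
Product: 2 tributyl{[(TBS)oxy]methyl}stannane
Conditions: TBSCl, imidazole, DMF, 23 °C
Reagents that add atoms: tert-butyldimethylsilyl chloride, CC(C)(C)[Si](C)(C)Cl
Why: Imidazole-mediated silylation of a primary alcohol gives the protected hydroxymethyl-transfer reagent.

Step 2
Reactants: 3 methyl 3-oxocyclohex-1-ene-1-carboxylate
Product: 4 methyl 2-iodo-3-oxocyclohex-1-ene-1-carboxylate
Conditions: I2, pyridine, CH2Cl2, 0 to 23 °C
Reagents that add atoms: iodine, II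
Why: α-Iodination of an enone by amine addition, iodination of the enolate and elimination places the halide on C2, the only vinylic CH.

Step 3
Reactants: 4 methyl 2-iodo-3-oxocyclohex-1-ene-1-carboxylate; 2 tributyl{[(TBS)oxy]methyl}stannane
Product: 5 methyl 2-{[(TBS)oxy]methyl}-3-oxocyclohex-1-ene-1-carboxylate
Conditions: Pd2(dba)3 (2.5 mol %), AsPh3 (20 mol %), CuI (10 mol %), NMP, 60 °C
Reagents that add atoms: none
Why: Stille cross-coupling of an α-iodoenone with an α-oxygenated methylstannane, whose CH2O group transfers in preference to butyl, installs the future lactone CH2O carbon, and the silyl ether keeps it from lactonising onto the neighbouring ester.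

Step 4
Reactants: 5 methyl 2-{[(TBS)oxy]methyl}-3-oxocyclohex-1-ene-1-carboxylate
Product: 6 methyl (3S)-2-{[(TBS)oxy]methyl}-3-hydroxycyclohex-1-ene-1-carboxylate
Conditions: (R)-1-methyl-3,3-diphenyltetrahydro-1H,3H-pyrrolo[1,2-c][1,3,2]oxazaborole (0.2 equiv), BH3·SMe2, THF, −20 °C
Reagents that add atoms: none
Why: Corey–Bakshi–Shibata reduction, in which the fully substituted alkenyl carbon is the large group and the ring CH2 the small one, so that the (R)-catalyst should give the (3S)-carbinol, the only reagent-controlled stereocentre of the route.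

Step 5
Reactants: 6 methyl (3S)-2-{[(TBS)oxy]methyl}-3-hydroxycyclohex-1-ene-1-carboxylate
Product: 7 methyl (1R,5S,6S)-6-{[(TBS)oxy]methyl}-5-hydroxy-7-oxabicyclo[4.1.0]heptane-1-carboxylate
Conditions: mCPBA, NaHCO3, CH2Cl2, 0 to 40 °C
Reagents that add atoms: 3-chloroperbenzoic acid, OOC(=O)c1cccc(Cl)c1
Why: Hydroxyl-directed (Henbest) epoxidation, in which hydrogen bonding of the peracid to the allylic OH delivers oxygen to the alkene face cis to the hydroxyl and so sets both oxirane carbons; the tetrasubstituted alkene should remain nucleophilic enough despite the ester.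

Step 6
Reactants: 7 methyl (1R,5S,6S)-6-{[(TBS)oxy]methyl}-5-hydroxy-7-oxabicyclo[4.1.0]heptane-1-carboxylate
Product: 8 methyl (1R,6R)-6-{[(TBS)oxy]methyl}-5-oxo-7-oxabicyclo[4.1.0]heptane-1-carboxylate
Conditions: Dess–Martin periodinane, NaHCO3, CH2Cl2, 23 °C
Reagents that add atoms: none
Why: Buffered Dess–Martin oxidation of the secondary alcohol leaves the epoxide and silyl ether intact and removes the relay stereocentre once it has fixed the epoxide.

Step 7
Reactants: 8 methyl (1R,6R)-6-{[(TBS)oxy]methyl}-5-oxo-7-oxabicyclo[4.1.0]heptane-1-carboxylate; 9 allylmagnesium bromide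
Product: 10 methyl (1R,5R,6S)-6-{[(TBS)oxy]methyl}-5-hydroxy-5-(prop-2-en-1-yl)-7-oxabicyclo[4.1.0]heptane-1-carboxylate
Conditions: THF, −78 °C; aqueous NH4Cl
Reagents that add atoms: none
Why: Grignard 1,2-addition is faster at the ketone than at the hindered ester and should occur anti to the adjacent epoxide C–O bond (Felkin–Anh/Cornforth control), so the new carbinol (5R) carries OH cis and allyl trans to the oxirane oxygen.

Step 8
Reactants: 10 methyl (1R,5R,6S)-6-{[(TBS)oxy]methyl}-5-hydroxy-5-(prop-2-en-1-yl)-7-oxabicyclo[4.1.0]heptane-1-carboxylate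
Product: 11 methyl (1R,2R)-2-{[(TBS)oxy]methyl}-1-hydroxy-3-oxo-2-(prop-2-en-1-yl)cyclohexane-1-carboxylate
Conditions: BF3·OEt2 (0.3 equiv), CH2Cl2, −78 to −20 °C
Reagents that add atoms: none
Why: Semipinacol rearrangement of a 2,3-epoxy alcohol: the Lewis acid opens the oxirane at C6 (the carbon remote from the ester) while the antiperiplanar allyl group shifts from the carbinol carbon with inversion at the terminus, so the quaternary centre (2R) carries allyl anti to the retained tertiary hydroxyl (1R) and the carbinol becomes the ketone.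

Step 9
Reactants: 11 methyl (1R,2R)-2-{[(TBS)oxy]methyl}-1-hydroxy-3-oxo-2-(prop-2-en-1-yl)cyclohexane-1-carboxylate
Product: 13 (3aR,7aR)-7a-hydroxy-3a-(prop-2-en-1-yl)hexahydro-2-benzofuran-1,4-dione, via diol ester 12 (not isolated)
Conditions: p-toluenesulfonic acid monohydrate (0.2 equiv), MeOH, 23 °C; solvent exchanged for toluene, 60 °C
Reagents that add atoms: none
Why: Acid-catalysed desilylation followed by lactonisation (5-exo-trig acyl substitution) of the CH2OH, which is gauche to the ester, should close the trans-fused γ-lactone without touching either stereocentre.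

Step 10
Reactants: 13 (3aR,7aR)-7a-hydroxy-3a-(prop-2-en-1-yl)hexahydro-2-benzofuran-1,4-dione
Product: 14 (3aR,7aR)-7a-hydroxy-3a-(prop-2-en-1-yl)-3a,7a-dihydro-2-benzofuran-1,4(3H,7H)-dione
Conditions: 2-iodoxybenzoic acid (IBX, 2.5 equiv), DMSO, 65 °C
Reagents that add atoms: none
Why: IBX dehydrogenation of a ketone can only give the C5=C6 enone, because C3a is quaternary and C5 carries the only α-hydrogens.

Step 11
Reactants: 14 (3aR,7aR)-7a-hydroxy-3a-(prop-2-en-1-yl)-3a,7a-dihydro-2-benzofuran-1,4(3H,7H)-dione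
Product: 15 [(3aR,7aR)-7a-hydroxy-1,4-dioxo-1,3,3a,4,7,7a-hexahydro-2-benzofuran-3a-yl]acetaldehyde
Conditions: OsO4 (2 mol %), NaIO4, 2,6-lutidine, dioxane/H2O, 23 °C
Reagents that add atoms: sodium periodate, [Na+].[O-]I(=O)(=O)=O
Why: Lemieux–Johnson cleavage, in which electrophilic OsO4 should take the terminal alkene in preference to the electron-poor enone; the trans disposition of the hydroxyl and the side chain excludes lactol formation.

Step 12
Reactants: 15 [(3aR,7aR)-7a-hydroxy-1,4-dioxo-1,3,3a,4,7,7a-hexahydro-2-benzofuran-3a-yl]acetaldehyde; 16 tert-butyl acetoacetate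
Product: 18 tert-butyl 2-acetyl-4-[(3aR,7aR)-7a-hydroxy-1,4-dioxo-1,3,3a,4,7,7a-hexahydro-2-benzofuran-3a-yl]butanoate (both epimers at C2), via alkylidene acetoacetate 17 (not isolated)
Conditions: piperidine (10 mol %), AcOH (10 mol %), diethyl 2,6-dimethyl-1,4-dihydropyridine-3,5-dicarboxylate (Hantzsch ester, 1.1 equiv), CH2Cl2, 23 °C
Reagents that add atoms: none
Why: Knoevenagel condensation followed in the same flask by Hantzsch-ester transfer hydrogenation of the doubly activated alkylidene (reductive alkylation) gives the mono-C-alkylated acetoacetate without a basic enolate alkylation and should leave the enone unreduced; the new α-carbon becomes sp2 in the next step.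

Step 13
Reactants: 18 tert-butyl 2-acetyl-4-[(3aR,7aR)-7a-hydroxy-1,4-dioxo-1,3,3a,4,7,7a-hexahydro-2-benzofuran-3a-yl]butanoate
Product: 19 tert-butyl (2Z)-2-{2-[(3aR,7aR)-7a-hydroxy-1,4-dioxo-1,3,3a,4,7,7a-hexahydro-2-benzofuran-3a-yl]ethyl}-3-{[(trifluoromethyl)sulfonyl]oxy}but-2-enoate
Conditions: LiOTf, Et3N, Tf2O, CH2Cl2, −78 to 0 °C
Reagents that add atoms: trifluoromethanesulfonic anhydride, O=S(=O)(OS(=O)(=O)C(F)(F)F)C(F)(F)F
Why: Enol triflation through the lithium-chelated enolate of the β-keto ester places the triflate cis to the ester (Z), and the amine base is too weak to ionise the tertiary alcohol.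

Step 14
Reactants: 20 furan-3-carbaldehyde; 21 dimethyl (1-diazo-2-oxopropyl)phosphonate
Product: 22 3-ethynylfuran
Conditions: K2CO3, MeOH, 0 to 23 °C
Reagents that add atoms: none
Why: Ohira–Bestmann (Seyferth–Gilbert) homologation converts the aldehyde into the terminal alkyne under mild base; the volatile product is carried forward as a solution.

Step 15
Reactants: 19 tert-butyl (2Z)-2-{2-[(3aR,7aR)-7a-hydroxy-1,4-dioxo-1,3,3a,4,7,7a-hexahydro-2-benzofuran-3a-yl]ethyl}-3-{[(trifluoromethyl)sulfonyl]oxy}but-2-enoate; 22 3-ethynylfuran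
Product: 24 (3aR,7aR)-3a-{2-[6-(furan-3-yl)-4-methyl-2-oxo-2H-pyran-3-yl]ethyl}-7a-hydroxy-3a,7a-dihydro-2-benzofuran-1,4(3H,7H)-dione (CNP0550188.1), via enynoate 23 (not isolated)
Conditions: PdCl2(PPh3)2 (5 mol %), CuI (10 mol %), iPr2NEt, MeCN, 23 °C; filtration through silica, CH2Cl2; AuCl(PPh3) (5 mol %), AgSbF6 (5 mol %), 23 °C
Reagents that add atoms: none
Why: Oxidative addition of zerovalent palladium to the vinyl triflate, transfer of the copper acetylide and reductive elimination form the pyrone C4–C5 bond and give enynoate 23 with the Z geometry retained (Sonogashira coupling). Cationic monovalent gold then binds the alkyne, the ester carbonyl oxygen attacks the furyl-bearing alkyne carbon to form O1–C6, the tert-butyl group leaves as isobutene and protodeauration releases the pyrone. The closest known reactions are the gold- or electrophile-promoted cyclisations of tert-butyl 2-alkynylbenzoates and (Z)-2-en-4-ynoates to isocoumarins and 2-pyrones. The pyrone ring closes in the 6-endo-dig mode and no stereocentre is formed. The step needs 6-endo rather than 5-exo closure, which the electron-rich 3-furyl group favours by stabilising positive charge at the distal alkyne carbon, and it needs alkyne and ester cis, which the chelation-controlled Z triflate provides. A hindered tertiary amine and neutral gold conditions are chosen to spare the β-hydroxy enone, which a stronger base could open by a retro-aldol path.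

**Compound list**

1 | (tributylstannyl)methanol | CCCC[Sn](CCCC)(CCCC)CO | starting material
2 | tributyl{[(TBS)oxy]methyl}stannane | CCCC[Sn](CCCC)(CCCC)CO[Si](C)(C)C(C)(C)C | intermediate
3 | methyl 3-oxocyclohex-1-ene-1-carboxylate | COC(=O)C1=CC(=O)CCC1 | starting material
4 | methyl 2-iodo-3-oxocyclohex-1-ene-1-carboxylate | COC(=O)C1=C(I)C(=O)CCC1 | intermediate
5 | methyl 2-{[(TBS)oxy]methyl}-3-oxocyclohex-1-ene-1-carboxylate | COC(=O)C1=C(CO[Si](C)(C)C(C)(C)C)C(=O)CCC1 | intermediate
6 | methyl (3S)-2-{[(TBS)oxy]methyl}-3-hydroxycyclohex-1-ene-1-carboxylate | COC(=O)C1=C(CO[Si](C)(C)C(C)(C)C)[C@@H](O)CCC1 | intermediate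
7 | methyl (1R,5S,6S)-6-{[(TBS)oxy]methyl}-5-hydroxy-7-oxabicyclo[4.1.0]heptane-1-carboxylate | COC(=O)[C@@]12CCC[C@H](O)[C@]1(CO[Si](C)(C)C(C)(C)C)O2 | intermediate
8 | methyl (1R,6R)-6-{[(TBS)oxy]methyl}-5-oxo-7-oxabicyclo[4.1.0]heptane-1-carboxylate | COC(=O)[C@@]12CCCC(=O)[C@]1(CO[Si](C)(C)C(C)(C)C)O2 | intermediate
9 | allylmagnesium bromide | C=CC[Mg]Br | starting material
10 | methyl (1R,5R,6S)-6-{[(TBS)oxy]methyl}-5-hydroxy-5-(prop-2-en-1-yl)-7-oxabicyclo[4.1.0]heptane-1-carboxylate | COC(=O)[C@@]12CCC[C@@](O)(CC=C)[C@]1(CO[Si](C)(C)C(C)(C)C)O2 | intermediate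
11 | methyl (1R,2R)-2-{[(TBS)oxy]methyl}-1-hydroxy-3-oxo-2-(prop-2-en-1-yl)cyclohexane-1-carboxylate | C=CC[C@]1(CO[Si](C)(C)C(C)(C)C)C(=O)CCC[C@]1(O)C(=O)OC | intermediate
12 | methyl (1R,2R)-1-hydroxy-2-(hydroxymethyl)-3-oxo-2-(prop-2-en-1-yl)cyclohexane-1-carboxylate (diol ester, not isolated) | C=CC[C@]1(CO)C(=O)CCC[C@]1(O)C(=O)OC | intermediate
13 | (3aR,7aR)-7a-hydroxy-3a-(prop-2-en-1-yl)hexahydro-2-benzofuran-1,4-dione | C=CC[C@@]12COC(=O)[C@@]1(O)CCCC2=O | intermediate
14 | (3aR,7aR)-7a-hydroxy-3a-(prop-2-en-1-yl)-3a,7a-dihydro-2-benzofuran-1,4(3H,7H)-dione | C=CC[C@@]12COC(=O)[C@@]1(O)CC=CC2=O | intermediate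
15 | [(3aR,7aR)-7a-hydroxy-1,4-dioxo-1,3,3a,4,7,7a-hexahydro-2-benzofuran-3a-yl]acetaldehyde | O=CC[C@@]12COC(=O)[C@@]1(O)CC=CC2=O | intermediate
16 | tert-butyl acetoacetate | CC(=O)CC(=O)OC(C)(C)C | starting material
17 | tert-butyl 2-acetyl-4-[(3aR,7aR)-7a-hydroxy-1,4-dioxo-1,3,3a,4,7,7a-hexahydro-2-benzofuran-3a-yl]but-2-enoate (alkylidene acetoacetate, not isolated) | CC(=O)C(=CC[C@@]12COC(=O)[C@@]1(O)CC=CC2=O)C(=O)OC(C)(C)C | intermediate
18 | tert-butyl 2-acetyl-4-[(3aR,7aR)-7a-hydroxy-1,4-dioxo-1,3,3a,4,7,7a-hexahydro-2-benzofuran-3a-yl]butanoate | CC(=O)C(CC[C@@]12COC(=O)[C@@]1(O)CC=CC2=O)C(=O)OC(C)(C)C | intermediate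
19 | tert-butyl (2Z)-2-{2-[(3aR,7aR)-7a-hydroxy-1,4-dioxo-1,3,3a,4,7,7a-hexahydro-2-benzofuran-3a-yl]ethyl}-3-{[(trifluoromethyl)sulfonyl]oxy}but-2-enoate | C/C(OS(=O)(=O)C(F)(F)F)=C(\CC[C@@]12COC(=O)[C@@]1(O)CC=CC2=O)C(=O)OC(C)(C)C | intermediate
20 | furan-3-carbaldehyde | O=Cc1ccoc1 | starting material
21 | dimethyl (1-diazo-2-oxopropyl)phosphonate | CC(=O)C(=[N+]=[N-])P(=O)(OC)OC | starting material
22 | 3-ethynylfuran | C#Cc1ccoc1 | intermediate
23 | tert-butyl (2Z)-5-(furan-3-yl)-2-{2-[(3aR,7aR)-7a-hydroxy-1,4-dioxo-1,3,3a,4,7,7a-hexahydro-2-benzofuran-3a-yl]ethyl}-3-methylpent-2-en-4-ynoate (enynoate, not isolated) | C/C(C#Cc1ccoc1)=C(\CC[C@@]12COC(=O)[C@@]1(O)CC=CC2=O)C(=O)OC(C)(C)C | intermediate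
24 | (3aR,7aR)-3a-{2-[6-(furan-3-yl)-4-methyl-2-oxo-2H-pyran-3-yl]ethyl}-7a-hydroxy-3a,7a-dihydro-2-benzofuran-1,4(3H,7H)-dione (CNP0550188.1) | Cc1cc(-c2ccoc2)oc(=O)c1CC[C@@]12COC(=O)[C@@]1(O)CC=CC2=O | target

**Step count**

Total: 15 steps. Longest linear sequence: 13 steps (3 to 24 through steps 2–13 and 15).

**Steps most likely to fail**

Step 8. The allyl group may migrate too slowly, so that the activated epoxide is consumed by a shift of the ring bond (ring contraction), by loss of the silyl ether or by external opening. The fallback sets out from 8 and comes back at 15; it uses a vinyl group, whose sp2 carbon shifts more readily, and derives the two-carbon tether by oxidation instead of cleavage. Vinylmagnesium bromide with CeCl3 in THF at −78 °C should add to 8 anti to the epoxide to give methyl (1R,5R,6S)-6-{[(TBS)oxy]methyl}-5-ethenyl-5-hydroxy-7-oxabicyclo[4.1.0]heptane-1-carboxylate F1. BF3·OEt2 should then induce the 1,2-vinyl shift to methyl (1R,2R)-2-{[(TBS)oxy]methyl}-2-ethenyl-1-hydroxy-3-oxocyclohexane-1-carboxylate F2. Acid in methanol should remove the silyl group to give methyl (1R,2R)-2-ethenyl-1-hydroxy-2-(hydroxymethyl)-3-oxocyclohexane-1-carboxylate F3, which on warming in toluene should close to (3aR,7aR)-3a-ethenyl-7a-hydroxyhexahydro-2-benzofuran-1,4-dione F4. IBX should give (3aR,7aR)-3a-ethenyl-7a-hydroxy-3a,7a-dihydro-2-benzofuran-1,4(3H,7H)-dione F5. An aldehyde-selective Wacker oxidation (PdCl2(MeCN)2, CuCl2, AgNO2, O2, tBuOH/MeNO2), steered to the terminal carbon by the neighbouring quaternary centre, should then deliver aldehyde 15.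

Step 5. Oxygen transfer to the ester-deactivated tetrasubstituted alkene may be slow, and hydrogen-bond control of the face may erode on heating. The fallback sets out from 5 and comes back at 7; it makes the epoxide on the enone, where the alkene is doubly activated toward nucleophiles. tert-Butyl hydroperoxide with catalytic 1,8-diazabicyclo[5.4.0]undec-7-ene (Weitz–Scheffer epoxidation) should give racemic methyl (1R*,6R*)-6-{[(TBS)oxy]methyl}-5-oxo-7-oxabicyclo[4.1.0]heptane-1-carboxylate F6. Reduction of F6 with BH3·SMe2 and the (R)-oxazaborolidine of step 4, stopped near half conversion, is a kinetic resolution: for the (1R,6R) enantiomer catalyst and substrate both favour hydride delivery anti to the epoxide, giving 7, while the slow enantiomer stays as ketone and is removed by chromatography.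

Step 15. The ring may close in the 5-exo mode to an alkylidene butenolide, the gold catalyst may be deactivated by amine or phosphine carried over from the coupling, or the amine may open the β-hydroxy enone during the coupling. The fallback sets out from 23, isolated by chromatography after the coupling of 19 and 22, and comes back at 24. The tert-butyl ester is cleaved with TFA in CH2Cl2 at 0 °C to (2Z)-5-(furan-3-yl)-2-{2-[(3aR,7aR)-7a-hydroxy-1,4-dioxo-1,3,3a,4,7,7a-hexahydro-2-benzofuran-3a-yl]ethyl}-3-methylpent-2-en-4-ynoic acid F7, and ZnBr2 in THF then promotes lactonisation of the free acid, a method known to favour six-membered pyranones over ylidene butenolides.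

Further compounds
F1 | step 8 | methyl (1R,5R,6S)-6-{[(TBS)oxy]methyl}-5-ethenyl-5-hydroxy-7-oxabicyclo[4.1.0]heptane-1-carboxylate | COC(=O)[C@@]12CCC[C@@](O)(C=C)[C@]1(CO[Si](C)(C)C(C)(C)C)O2
F2 | step 8 | methyl (1R,2R)-2-{[(TBS)oxy]methyl}-2-ethenyl-1-hydroxy-3-oxocyclohexane-1-carboxylate | C=C[C@]1(CO[Si](C)(C)C(C)(C)C)C(=O)CCC[C@]1(O)C(=O)OC
F3 | step 8 | methyl (1R,2R)-2-ethenyl-1-hydroxy-2-(hydroxymethyl)-3-oxocyclohexane-1-carboxylate | C=C[C@]1(CO)C(=O)CCC[C@]1(O)C(=O)OC
F4 | step 8 | (3aR,7aR)-3a-ethenyl-7a-hydroxyhexahydro-2-benzofuran-1,4-dione | C=C[C@@]12COC(=O)[C@@]1(O)CCCC2=O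
F5 | step 8 | (3aR,7aR)-3a-ethenyl-7a-hydroxy-3a,7a-dihydro-2-benzofuran-1,4(3H,7H)-dione | C=C[C@@]12COC(=O)[C@@]1(O)CC=CC2=O
F6 | step 5 | rac-methyl (1R*,6R*)-6-{[(TBS)oxy]methyl}-5-oxo-7-oxabicyclo[4.1.0]heptane-1-carboxylate (racemate, cis-fused oxirane) | COC(=O)C12CCCC(=O)C1(CO[Si](C)(C)C(C)(C)C)O2
F7 | step 15 | (2Z)-5-(furan-3-yl)-2-{2-[(3aR,7aR)-7a-hydroxy-1,4-dioxo-1,3,3a,4,7,7a-hexahydro-2-benzofuran-3a-yl]ethyl}-3-methylpent-2-en-4-ynoic acid | C/C(C#Cc1ccoc1)=C(\CC[C@@]12COC(=O)[C@@]1(O)CC=CC2=O)C(=O)O
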